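**Retrosynthetic overview**
- Target 1 ⇐ C11 hydroxymethyl by Stille coupling of a C4 enol triflate (last step); 7β,8α-diol with the 10-O-ester ⇐ β-face epoxidation of an allylic p-coumarate and ester-assisted inversion at C8.
- Allylic C10 alcohol ⇐ NaBH4 reduction of a thioester; enol triflate ⇐ C4 ketone.
- Cyclopentene ring (formed second) ⇐ phosphine-catalysed [3+2] annulation of an allenic thioester onto a (6S)-6-acyloxy-2H-pyran-3(6H)-one, anti to the acyloxy group.
- Pyranone ring (formed first, key step) ⇐ oxidative ring expansion of furfuryl alcohol (Achmatowicz), then dynamic kinetic acylation with (S)-3-methylpentanoic acid to set C1.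
- Side pieces: p-coumaric acid ⇐ Heck reaction of 4-iodophenol with acrylic acid; allenic thioester ⇐ but-3-ynoic acid and ethanethiol.

Assumption: (S)-3-methylpentanoic acid and but-3-ynoic acid are bought as such. Locants in the text use iridoid numbering (C1 acetal carbon, O2, C3, C4, ring-fusion C5 and C9, C6 to C8 in the cyclopentane, C10 on C8, C11 on C4); β is the face of H-5 and H-9.

**Step 1**
Reactants: 2 furfuryl alcohol (furan-2-ylmethanol)
Product: 3 6-hydroxy-2H-pyran-3(6H)-one (racemic lactol)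
Conditions: NBS, NaHCO3, THF/H2O (4:1), 0 °C
Reagents that add atoms: water (O)
Why: Achmatowicz rearrangement: bromonium oxidation of the furan gives a 2,5-dihydrofuran hemiketal that opens to the cis-ene-dione and recloses through the side-chain OH, expanding the furan into the six-membered hemiacetal enone; the anomeric carbon stays configurationally labile.

**Step 2**
Reactants: 3 6-hydroxy-2H-pyran-3(6H)-one; 4 (3S)-3-methylpentanoic acid
Product: 6 (6S)-6-{[(3S)-3-methylpentanoyl]oxy}-2H-pyran-3(6H)-one, via mixed pivalic anhydride 5 (not isolated)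
Conditions: 4, PivCl, i-Pr2NEt, CH2Cl2, 0 °C; then 3, (S)-BTM [(S)-2-phenyl-2,3-dihydroimidazo[2,1-b][1,3]benzothiazole] (5 mol %), −20 °C
Reagents that add atoms: none
Why: Dynamic kinetic acylation by chiral isothiourea acyl-transfer catalysis (known for this lactol with simple anhydrides): the lactol epimerises through ring opening while the catalyst-bound 3-methylpentanoyl group acylates one enantiomer faster, setting C1 as S; the sense is catalyst-controlled, so (R)-BTM is used instead if the test run gives 6R.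

**Step 3**
Reactants: 7 but-3-ynoic acid; 8 ethanethiol
Product: 10 S-ethyl buta-2,3-dienethioate, via S-ethyl but-3-ynethioate 9 (not isolated)
Conditions: DCC, DMAP (5 mol %), CH2Cl2, −20 to 0 °C; then Et3N (10 mol %), 0 °C
Reagents that add atoms: none
Why: Steglich thioesterification followed by base-catalysed propargyl-to-allenyl isomerisation into conjugation, as in standard allenoate preparations from but-3-ynoates.

**Step 4**
Reactants: 6 (6S)-6-{[(3S)-3-methylpentanoyl]oxy}-2H-pyran-3(6H)-one; 10 S-ethyl buta-2,3-dienethioate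
Product: 11 S-ethyl (1S,4aS,7aS)-1-{[(3S)-3-methylpentanoyl]oxy}-4-oxo-1,3,4,4a,5,7a-hexahydrocyclopenta[c]pyran-7-carbothioate (cis-fused)
Conditions: PPh3 (20 mol %), toluene, 25 → 60 °C
Reagents that add atoms: none
Why: Proposed new method: a Lu-type phosphine-catalysed [3+2] annulation run with an allenic thioester, in which PPh3 adds to the β-carbon of 10 to give a phosphonium dienolate whose α-carbon attacks C9 of 6 anti to the C1 acyloxy group, the enolate closes at the γ-carbon, and proton shift with loss of PPh3 gives the cis-fused cyclopentene (sets C5 and C9, both H on the face of the 1-acyloxy group); the closest known reaction is the same annulation of ethyl buta-2,3-dienoate with 6-acyloxy-2H-pyran-3(6H)-ones, and the thioester is used because NaBH4 later reduces it without touching the C1 ester.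

**Step 5**
Reactants: 11 keto thioester
Product: 12 S-ethyl (1S,4aS,7aS)-1-{[(3S)-3-methylpentanoyl]oxy}-4-[(trifluoromethanesulfonyl)oxy]-1,4a,5,7a-tetrahydrocyclopenta[c]pyran-7-carbothioate
Conditions: KN(SiMe3)2 (1.05 equiv), THF, −78 °C; then PhNTf2
Reagents that add atoms: N-phenylbis(trifluoromethanesulfonimide), PhNTf2 (O=S(=O)(N(c1ccccc1)S(=O)(=O)C(F)(F)F)C(F)(F)F)
Why: Kinetic enolate O-triflation: the bulky amide should remove the unhindered C3 methylene proton rather than the ring-fusion C5 methine, giving the C3=C4 enol triflate, which also deactivates the enol ether for the following steps; the regiochemistry is the point to confirm by NMR.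

**Step 6**
Reactants: 12 enol triflate thioester
Product: 13 (1S,4aS,7aS)-7-(hydroxymethyl)-4-[(trifluoromethanesulfonyl)oxy]-1,4a,5,7a-tetrahydrocyclopenta[c]pyran-1-yl (3S)-3-methylpentanoate
Conditions: NaBH4, CeCl3·7H2O, THF/EtOH (3:1), −10 → 10 °C
Reagents that add atoms: none
Why: Chemoselective Luche-type borohydride reduction: the thioester is reduced through the enal to the allylic alcohol (1,2-selective with CeCl3), while the C1 carboxylic ester and the enol triflate are inert.

**Step 7**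
Reactants: 14 4-iodophenol; 15 acrylic acid
Product: 16 (2E)-3-(4-hydroxyphenyl)prop-2-enoic acid (p-coumaric acid)
Conditions: Pd(OAc)2 (1 mol %), Et3N, H2O/MeCN, 80 °C
Reagents that add atoms: none
Why: Ligand-free Mizoroki–Heck reaction of an aryl iodide with an acrylate; syn-insertion and syn-β-hydride elimination give the E-alkene.

**Step 8**
Reactants: 13 allylic alcohol; 16 p-coumaric acid
Product: 17 [(1S,4aS,7aS)-1-{[(3S)-3-methylpentanoyl]oxy}-4-[(trifluoromethanesulfonyl)oxy]-1,4a,5,7a-tetrahydrocyclopenta[c]pyran-7-yl]methyl (2E)-3-(4-hydroxyphenyl)prop-2-enoate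
Conditions: PPh3, DIAD, THF, 0 °C
Reagents that add atoms: none
Why: Mitsunobu esterification: the primary allylic alcohol is activated as the oxyphosphonium and displaced by the carboxylate, the much less acidic phenol not competing.

**Step 9**
Reactants: 17 allylic p-coumarate
Product: 20 [(1S,4aS,6S,7R,7aS)-6,7-dihydroxy-1-{[(3S)-3-methylpentanoyl]oxy}-4-[(trifluoromethanesulfonyl)oxy]-1,4a,5,6,7,7a-hexahydrocyclopenta[c]pyran-7-yl]methyl (2E)-3-(4-hydroxyphenyl)prop-2-enoate, via 7β,8β-epoxide 18 (not isolated), via dioxolanylium ion 19 (not isolated)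
Conditions: mCPBA (1.2 equiv), CH2Cl2, 0 °C; then THF/H2O (10:1), (+)-CSA (10 mol %), 0 °C → rt
Reagents that add atoms: mCPBA (OOC(=O)c1cccc(Cl)c1); water (O)
Why: Prilezhaev epoxidation of the only electron-rich alkene from the convex β-face, then acid-triggered 5-exo attack of the C10 ester carbonyl on tertiary C8 from the α-face (anchimeric assistance, ion 19) and hydrolysis with the acyl group settling on primary O-10; this gives 7β-OH with retention and 8α-OH with inversion.

**Step 10**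
Reactants: 20 enol triflate diol
Product: 1 [(1S,4aS,6S,7R,7aS)-6,7-dihydroxy-4-(hydroxymethyl)-1-{[(3S)-3-methylpentanoyl]oxy}-1,4a,5,6,7,7a-hexahydrocyclopenta[c]pyran-7-yl]methyl (2E)-3-(4-hydroxyphenyl)prop-2-enoate
Conditions: Bu3SnCH2OH (1.5 equiv), Pd(PPh3)4 (5 mol %), LiCl (3 equiv), 1,4-dioxane, 80 °C
Reagents that add atoms: (tributylstannyl)methanol, Bu3SnCH2OH (CCCC[Sn](CCCC)(CCCC)CO)
Why: Migita–Kosugi–Stille coupling: zerovalent palladium inserts into the enol triflate, the hydroxymethyl group transfers from tin (LiCl-assisted) and reductive elimination installs C11 without protecting groups, unveiling the acid-labile enol ether only at the end.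

**Compound list**
1 | [(1S,4aS,6S,7R,7aS)-6,7-dihydroxy-4-(hydroxymethyl)-1-{[(3S)-3-methylpentanoyl]oxy}-1,4a,5,6,7,7a-hexahydrocyclopenta[c]pyran-7-yl]methyl (2E)-3-(4-hydroxyphenyl)prop-2-enoate | CC[C@H](C)CC(=O)O[C@@H]1OC=C(CO)[C@H]2C[C@H](O)[C@](O)(COC(=O)/C=C/c3ccc(O)cc3)[C@@H]12 | target
2 | furfuryl alcohol | OCc1ccco1 | starting material
3 | 6-hydroxy-2H-pyran-3(6H)-one (racemic, labile anomeric centre) | OC1OCC(=O)C=C1 | intermediate
4 | (3S)-3-methylpentanoic acid | CC[C@H](C)CC(=O)O | starting material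
5 | (3S)-3-methylpentanoic pivalic anhydride | CC[C@H](C)CC(=O)OC(=O)C(C)(C)C | intermediate
6 | (6S)-6-{[(3S)-3-methylpentanoyl]oxy}-2H-pyran-3(6H)-one | CC[C@H](C)CC(=O)O[C@@H]1OCC(=O)C=C1 | intermediate
7 | but-3-ynoic acid | C#CCC(=O)O | starting material
8 | ethanethiol | CCS | starting material
9 | S-ethyl but-3-ynethioate | C#CCC(=O)SCC | intermediate
10 | S-ethyl buta-2,3-dienethioate | C=C=CC(=O)SCC | intermediate
11 | S-ethyl (1S,4aS,7aS)-1-{[(3S)-3-methylpentanoyl]oxy}-4-oxo-1,3,4,4a,5,7a-hexahydrocyclopenta[c]pyran-7-carbothioate | CC[C@H](C)CC(=O)O[C@@H]1OCC(=O)[C@H]2CC=C(C(=O)SCC)[C@@H]12 | intermediate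
12 | S-ethyl (1S,4aS,7aS)-1-{[(3S)-3-methylpentanoyl]oxy}-4-[(trifluoromethanesulfonyl)oxy]-1,4a,5,7a-tetrahydrocyclopenta[c]pyran-7-carbothioate | CC[C@H](C)CC(=O)O[C@@H]1OC=C(OS(=O)(=O)C(F)(F)F)[C@H]2CC=C(C(=O)SCC)[C@@H]12 | intermediate
13 | (1S,4aS,7aS)-7-(hydroxymethyl)-4-[(trifluoromethanesulfonyl)oxy]-1,4a,5,7a-tetrahydrocyclopenta[c]pyran-1-yl (3S)-3-methylpentanoate | CC[C@H](C)CC(=O)O[C@@H]1OC=C(OS(=O)(=O)C(F)(F)F)[C@H]2CC=C(CO)[C@@H]12 | intermediate
14 | 4-iodophenol | Oc1ccc(I)cc1 | starting material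
15 | acrylic acid | C=CC(=O)O | starting material
16 | (2E)-3-(4-hydroxyphenyl)prop-2-enoic acid | OC(=O)/C=C/c1ccc(O)cc1 | intermediate
17 | [(1S,4aS,7aS)-1-{[(3S)-3-methylpentanoyl]oxy}-4-[(trifluoromethanesulfonyl)oxy]-1,4a,5,7a-tetrahydrocyclopenta[c]pyran-7-yl]methyl (2E)-3-(4-hydroxyphenyl)prop-2-enoate | CC[C@H](C)CC(=O)O[C@@H]1OC=C(OS(=O)(=O)C(F)(F)F)[C@H]2CC=C(COC(=O)/C=C/c3ccc(O)cc3)[C@@H]12 | intermediate
18 | 7β,8β-epoxide of 17 (epoxide oxygen on the face of H-5 and H-9) | CC[C@H](C)CC(=O)O[C@@H]1OC=C(OS(=O)(=O)C(F)(F)F)[C@H]2C[C@@H]3O[C@]3(COC(=O)/C=C/c4ccc(O)cc4)[C@@H]12 | intermediate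
19 | spiro 2-[(E)-2-(4-hydroxyphenyl)ethenyl]-1,3-dioxolan-2-ylium ion spanning O-8 (α) and O-10, with free 7β-OH | CC[C@H](C)CC(=O)O[C@@H]1OC=C(OS(=O)(=O)C(F)(F)F)[C@H]2C[C@H](O)[C@]3(CO[C+](/C=C/c4ccc(O)cc4)O3)[C@@H]12 | intermediate
20 | [(1S,4aS,6S,7R,7aS)-6,7-dihydroxy-1-{[(3S)-3-methylpentanoyl]oxy}-4-[(trifluoromethanesulfonyl)oxy]-1,4a,5,6,7,7a-hexahydrocyclopenta[c]pyran-7-yl]methyl (2E)-3-(4-hydroxyphenyl)prop-2-enoate | CC[C@H](C)CC(=O)O[C@@H]1OC=C(OS(=O)(=O)C(F)(F)F)[C@H]2C[C@H](O)[C@](O)(COC(=O)/C=C/c3ccc(O)cc3)[C@@H]12 | intermediate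

**Step count**
Total: 10 steps. Longest linear sequence: 8 steps (1, 2, 4, 5, 6, 8, 9, 10, from furfuryl alcohol).

**Three steps most likely to fail**

Step 4 (the new annulation; an allenic thioester may oligomerise or react sluggishly). The fallback sets out from 6 (with 7) and returns at 11. But-3-ynoic acid 7 is esterified with allyl alcohol (DCC, DMAP, then Et3N) to allyl buta-2,3-dienoate F1. F1 undergoes the known ester-allenoate Lu annulation with 6 (PPh3, toluene) to give the bicyclic allyl ester F2. Pd(PPh3)4 with morpholine removes the allyl group to give the carboxylic acid F3. EDC·HCl, DMAP and ethanethiol then convert F3 into thioester 11.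

Step 9 (one-pot epoxidation and ester-assisted opening; face selectivity, attack at C7 or hydride shift could interfere). The fallback sets out from 13 and returns at 20. Hydroxyl-directed epoxidation of 13 (VO(acac)2, t-BuOOH, CH2Cl2, 0 °C) gives the 7β,8β-epoxy alcohol F4. Acid-catalysed hydrolysis (HClO4 cat., THF/H2O) opens the tertiary C8 with inversion to the 7β,8α,10-triol F5. Mitsunobu esterification of F5 with 16 (PPh3, DIAD) at the primary hydroxyl gives 20.

Step 10 (late Stille coupling on a densely functionalised α-alkoxy enol triflate). The fallback sets out from 20 and returns at 1. Reductive carbonylation (Pd(OAc)2, 1,3-bis(diphenylphosphino)propane, CO 1 atm, Et3SiH, DMF, 60 °C) gives the C4 carbaldehyde F6. Luche reduction of F6 (NaBH4, CeCl3·7H2O, MeOH/THF, −78 °C) reduces only the aldehyde and gives 1.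

**Further compounds**
F1 | step 4 | allyl buta-2,3-dienoate | C=C=CC(=O)OCC=C
F2 | step 4 | prop-2-en-1-yl (1S,4aS,7aS)-1-{[(3S)-3-methylpentanoyl]oxy}-4-oxo-1,3,4,4a,5,7a-hexahydrocyclopenta[c]pyran-7-carboxylate | CC[C@H](C)CC(=O)O[C@@H]1OCC(=O)[C@H]2CC=C(C(=O)OCC=C)[C@@H]12
F3 | step 4 | (1S,4aS,7aS)-1-{[(3S)-3-methylpentanoyl]oxy}-4-oxo-1,3,4,4a,5,7a-hexahydrocyclopenta[c]pyran-7-carboxylic acid | CC[C@H](C)CC(=O)O[C@@H]1OCC(=O)[C@H]2CC=C(C(=O)O)[C@@H]12
F4 | step 9 | 7β,8β-epoxide of alcohol 13 (epoxy alcohol) | CC[C@H](C)CC(=O)O[C@@H]1OC=C(OS(=O)(=O)C(F)(F)F)[C@H]2C[C@@H]3O[C@]3(CO)[C@@H]12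
F5 | step 9 | (1S,4aS,6S,7R,7aS)-6,7-dihydroxy-7-(hydroxymethyl)-4-[(trifluoromethanesulfonyl)oxy]-1,4a,5,6,7,7a-hexahydrocyclopenta[c]pyran-1-yl (3S)-3-methylpentanoate | CC[C@H](C)CC(=O)O[C@@H]1OC=C(OS(=O)(=O)C(F)(F)F)[C@H]2C[C@H](O)[C@](O)(CO)[C@@H]12
F6 | step 10 | [(1S,4aS,6S,7R,7aS)-4-formyl-6,7-dihydroxy-1-{[(3S)-3-methylpentanoyl]oxy}-1,4a,5,6,7,7a-hexahydrocyclopenta[c]pyran-7-yl]methyl (2E)-3-(4-hydroxyphenyl)prop-2-enoate | CC[C@H](C)CC(=O)O[C@@H]1OC=C(C=O)[C@H]2C[C@H](O)[C@](O)(COC(=O)/C=C/c3ccc(O)cc3)[C@@H]12
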